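**Strategy**

Everything rests on disconnecting the benzo A-ring (C4a, C5, C6, C7, C8, C8a) from a finished 2-aryl-3-methoxy-γ-pyrone. The feature exploited is the resorcinol pattern 5-OH/6-CH3/7-O of that ring, flanked by the pyranone C4a=C8a bond: it is what a pyranonylketene and a methyl-substituted ynol ether give when they combine. In one operation, Wolff rearrangement of the pyranonyl diazoketone, [2+2] addition to 1-(triisopropylsilyloxy)propyne, 4π-opening and 6π-closure forge C8a–C8, C5–C6, C7–C8 and C4a–C5 and leave O1 where it already was. The precursor is a kojic-acid-derived 4-pyranone bearing the anisyl group, the methoxy group and a diazoacetyl group on the carbon next to the ring oxygen. C8 is oxygenated afterwards.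

Key step: step 7

Remark: the target has no stereocentre, so "single enantiomer" is read as the one achiral compound; no step has to set or preserve configuration.

**Route**

Step 1
Reactants: 1 kojic acid (5-hydroxy-2-(hydroxymethyl)-4H-pyran-4-one)
Product: 2 5-hydroxy-2-(hydroxymethyl)-6-iodo-4H-pyran-4-one
Conditions: I2 (1.0 equiv), Na2CO3, H2O, rt; then aq. HCl
Reagents that add atoms: iodine, II
Why: Electrophilic iodination of the phenol-like 3-hydroxy-4-pyranone should occur at C6, the enol carbon ortho to the 5-OH, which is where kojic acid takes up electrophiles in general.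

Step 2
Reactants: 2 5-hydroxy-2-(hydroxymethyl)-6-iodo-4H-pyran-4-one
Product: 3 2-(hydroxymethyl)-6-iodo-5-methoxy-4H-pyran-4-one
Conditions: MeI (1.2 equiv), K2CO3, DMF, rt
Reagents that add atoms: iodomethane, CI
Why: Williamson O-methylation in which carbonate deprotonates only the acidic enolic 5-OH, so the primary alcohol stays free and the metal-chelating hydroxypyranone unit is capped before the palladium step.

Step 3
Reactants: 3 2-(hydroxymethyl)-6-iodo-5-methoxy-4H-pyran-4-one; 4 4-methoxyphenylboronic acid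
Product: 5 2-(hydroxymethyl)-5-methoxy-6-(4-methoxyphenyl)-4H-pyran-4-one
Conditions: Pd(dppf)Cl2 (5 mol%), K2CO3, 1,4-dioxane/H2O, 80 °C
Reagents that add atoms: none
Why: Suzuki–Miyaura coupling, in which the C6–I bond of this vinylogous acyl iodide should add quickly to Pd(0) and the free hydroxymethyl group is tolerated.

Step 4
Reactants: 5 2-(hydroxymethyl)-5-methoxy-6-(4-methoxyphenyl)-4H-pyran-4-one
Product: 6 5-methoxy-6-(4-methoxyphenyl)-4-oxo-4H-pyran-2-carboxylic acid
Conditions: TEMPO (20 mol%), PhI(OAc)2 (2.2 equiv), MeCN/H2O, rt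
Reagents that add atoms: water, O
Why: Oxoammonium (TEMPO/PhI(OAc)2) oxidation in aqueous acetonitrile should take the primary alcohol through the aldehyde hydrate to the acid without affecting the pyranone or the anisyl ring, as comenic acid ethers are made from kojic acid ethers.

Step 5
Reactants: 6 5-methoxy-6-(4-methoxyphenyl)-4-oxo-4H-pyran-2-carboxylic acid
Product: 8 2-(2-diazoacetyl)-5-methoxy-6-(4-methoxyphenyl)-4H-pyran-4-one, via acid chloride 7 (not isolated)
Conditions: (COCl)2, DMF (cat.), CH2Cl2, 0 °C → rt; evaporate; CH2N2 (3 equiv), Et2O/THF, 0 °C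
Reagents that add atoms: oxalyl chloride, O=C(Cl)C(Cl)=O (chlorine of 7 only); diazomethane, C=[N+]=[N-]
Why: Acylation of diazomethane by an acid chloride (first stage of the Arndt–Eistert sequence) should be clean because the acyl carbon sits on an sp2 carbon with no α-hydrogen and the excess diazomethane removes the HCl that would otherwise give the chloromethyl ketone.

Step 6
Reactants: 9 ethyl acetate
Product: 12 1-(triisopropylsilyloxy)prop-1-yne, via dibromo enolate 10 (not isolated), via lithium ynolate 11 (not isolated)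
Conditions: LiTMP (2.2 equiv), CH2Br2, THF, −78 °C; 9; then n-BuLi, −78 → 0 °C; then TIPSCl, −78 °C → rt
Reagents that add atoms: dibromomethane, BrCBr; chlorotriisopropylsilane, CC(C)[Si](Cl)(C(C)C)C(C)C; lithium 2,2,6,6-tetramethylpiperidide, [Li+].CC1(C)CCCC(C)(C)[N-]1 (lithium counter-ion of 10 and 11 only)
Why: Kowalski ynolate synthesis, in which LiCHBr2 adds to the ester, the adduct collapses to the dibromo enolate, bromine–lithium exchange triggers a carbenoid 1,2-methyl shift to the ynolate, and the bulky silyl chloride traps it on oxygen.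

Step 7
Reactants: 8 2-(2-diazoacetyl)-5-methoxy-6-(4-methoxyphenyl)-4H-pyran-4-one; 12 1-(triisopropylsilyloxy)prop-1-yne
Product: 17 5-hydroxy-3-methoxy-2-(4-methoxyphenyl)-6-methyl-7-(triisopropylsilyloxy)-4H-chromen-4-one, via pyranonylketene 13 (not isolated), via cyclobutenone 14 (not isolated), via dienylketene 15 (not isolated), via cyclohexadienone 16 (not isolated)
Conditions: 12 (2 equiv), hν (420–450 nm LED), degassed ClCH2CH2Cl, rt; then 80 °C
Reagents that add atoms: none
Why: Excitation of the diazoketone expels N2 and pyranone C2 shifts to the carbene carbon (Wolff rearrangement, C8a–C8) to give ketene 13, which adds across ynol ether 12 in a [2+2] cycloaddition (C5–C6, C7–C8) to cyclobutenone 14, and 14 opens reversibly (4π, conrotatory) to dienylketene 15. The isomer of 15 that has the ketene carbon cis to the pyranone closes the six-membered A-ring by 6π-electrocyclisation onto pyranone C3 (C4a–C5) to dienone 16, and enolisation, driven by aromatisation and the hydrogen bond to the C4 carbonyl, should give phenol 17. The closest known reaction type is the Danheiser benzannulation of photochemically generated vinyl- and arylketenes with siloxyalkynes. No stereocentre is created in 17, and those of 14 and 16 are transient and racemic. The selectivity needed is the orientation of the [2+2] step, and the ynol ether secures it: its methyl-substituted carbon is the nucleophilic end and attacks the central carbon of the ketene, which puts CH3 at C6 beside the new 5-OH and the silyloxy group at C7. Closure can only reach C3 of the pyranone, so O1 ends up on C8a without ambiguity; light of 420–450 nm is chosen because only the diazoketone should absorb there, which spares the 3-methoxypyranone and flavone chromophores, and the final heating drives residual 14 through to 17.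

Step 8
Reactants: 17 5-hydroxy-3-methoxy-2-(4-methoxyphenyl)-6-methyl-7-(triisopropylsilyloxy)-4H-chromen-4-one
Product: 18 8-bromo-5-hydroxy-3-methoxy-2-(4-methoxyphenyl)-6-methyl-7-(triisopropylsilyloxy)-4H-chromen-4-one
Conditions: NBS (1.05 equiv), CH2Cl2, 0 °C, dark
Reagents that add atoms: N-bromosuccinimide, O=C1CCC(=O)N1Br
Why: Electrophilic aromatic bromination should go to C8, the only unsubstituted A-ring carbon, activated by the para 5-OH, the ortho 7-silyloxy group and O1, while the anisyl ring is far less nucleophilic.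

Step 9
Reactants: 18 8-bromo-5-hydroxy-3-methoxy-2-(4-methoxyphenyl)-6-methyl-7-(triisopropylsilyloxy)-4H-chromen-4-one
Product: 20 5,7-dihydroxy-3,8-dimethoxy-2-(4-methoxyphenyl)-6-methyl-4H-chromen-4-one, via desilylated bromophenol 19 (not isolated)
Conditions: NaOMe (excess, MeOH), CuBr (20 mol%), DMF, 110 °C; then aq. HCl
Reagents that add atoms: sodium methoxide, [Na+].[O-]C
Why: Methoxide first cleaves the aryl silyl ether to phenoxide 19, and copper(I) then promotes Ullmann-type replacement of the C8 bromide by methoxide, a reaction type established on 6- and 8-bromo-5,7-dihydroxyflavones, before acidification releases the target.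

**Compound list**

1 | kojic acid, 5-hydroxy-2-(hydroxymethyl)-4H-pyran-4-one | OCc1cc(=O)c(O)co1 | starting material
2 | 5-hydroxy-2-(hydroxymethyl)-6-iodo-4H-pyran-4-one | OCc1cc(=O)c(O)c(I)o1 | intermediate
3 | 2-(hydroxymethyl)-6-iodo-5-methoxy-4H-pyran-4-one | OCc1cc(=O)c(OC)c(I)o1 | intermediate
4 | 4-methoxyphenylboronic acid | COc1ccc(B(O)O)cc1 | starting material
5 | 2-(hydroxymethyl)-5-methoxy-6-(4-methoxyphenyl)-4H-pyran-4-one | COc1ccc(-c2oc(CO)cc(=O)c2OC)cc1 | intermediate
6 | 5-methoxy-6-(4-methoxyphenyl)-4-oxo-4H-pyran-2-carboxylic acid | COc1ccc(-c2oc(C(=O)O)cc(=O)c2OC)cc1 | intermediate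
7 | 5-methoxy-6-(4-methoxyphenyl)-4-oxo-4H-pyran-2-carbonyl chloride (not isolated) | COc1ccc(-c2oc(C(=O)Cl)cc(=O)c2OC)cc1 | intermediate
8 | 2-(2-diazoacetyl)-5-methoxy-6-(4-methoxyphenyl)-4H-pyran-4-one | COc1ccc(-c2oc(C(=O)C=[N+]=[N-])cc(=O)c2OC)cc1 | intermediate
9 | ethyl acetate | CCOC(C)=O | starting material
10 | lithium 1,1-dibromoprop-1-en-2-olate (not isolated) | [Li+].CC([O-])=C(Br)Br | intermediate
11 | lithium prop-1-yn-1-olate (not isolated) | [Li+].CC#C[O-] | intermediate
12 | 1-(triisopropylsilyloxy)prop-1-yne | CC#CO[Si](C(C)C)(C(C)C)C(C)C | intermediate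
13 | [5-methoxy-6-(4-methoxyphenyl)-4-oxo-4H-pyran-2-yl]ketene (not isolated) | COc1ccc(-c2oc(C=C=O)cc(=O)c2OC)cc1 | intermediate
14 | 4-[5-methoxy-6-(4-methoxyphenyl)-4-oxo-4H-pyran-2-yl]-2-methyl-3-(triisopropylsilyloxy)cyclobut-2-en-1-one (racemic, not isolated) | COc1ccc(-c2oc(C3C(=O)C(C)=C3O[Si](C(C)C)(C(C)C)C(C)C)cc(=O)c2OC)cc1 | intermediate
15 | (3E)-4-[5-methoxy-6-(4-methoxyphenyl)-4-oxo-4H-pyran-2-yl]-2-methyl-3-(triisopropylsilyloxy)buta-1,3-dien-1-one, ketene carbon cis to the pyranone (not isolated) | COc1ccc(-c2oc(/C=C(/O[Si](C(C)C)(C(C)C)C(C)C)C(C)=C=O)cc(=O)c2OC)cc1 | intermediate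
16 | 3-methoxy-2-(4-methoxyphenyl)-6-methyl-7-(triisopropylsilyloxy)-4aH-chromene-4,5-dione (racemic keto tautomer of 17, not isolated) | COc1ccc(C2=C(OC)C(=O)C3C(=O)C(C)=C(O[Si](C(C)C)(C(C)C)C(C)C)C=C3O2)cc1 | intermediate
17 | 5-hydroxy-3-methoxy-2-(4-methoxyphenyl)-6-methyl-7-(triisopropylsilyloxy)-4H-chromen-4-one | COc1ccc(-c2oc3cc(O[Si](C(C)C)(C(C)C)C(C)C)c(C)c(O)c3c(=O)c2OC)cc1 | intermediate
18 | 8-bromo-5-hydroxy-3-methoxy-2-(4-methoxyphenyl)-6-methyl-7-(triisopropylsilyloxy)-4H-chromen-4-one | COc1ccc(-c2oc3c(Br)c(O[Si](C(C)C)(C(C)C)C(C)C)c(C)c(O)c3c(=O)c2OC)cc1 | intermediate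
19 | 8-bromo-5,7-dihydroxy-3-methoxy-2-(4-methoxyphenyl)-6-methyl-4H-chromen-4-one (present as its sodium phenoxide, not isolated) | COc1ccc(-c2oc3c(Br)c(O)c(C)c(O)c3c(=O)c2OC)cc1 | intermediate
20 | 5,7-dihydroxy-3,8-dimethoxy-2-(4-methoxyphenyl)-6-methyl-4H-chromen-4-one | COc1ccc(-c2oc3c(OC)c(O)c(C)c(O)c3c(=O)c2OC)cc1 | target

**Step count and risk**

Total step count: 9. Longest linear sequence: 8 steps (steps 1–5 and 7–9 from kojic acid); step 6 is a one-step side branch.

Steps most likely to fail:

1. Step 7. Light may be absorbed by the pyranone or by the flavone product and start secondary photoreactions (for example hydrogen abstraction from the 3-methoxy group by the excited carbonyl). The Wolff rearrangement may also be slow at long wavelength, so that ketene dimerisation or diazo decomposition outruns the cycloaddition. The fallback generates the same ketene without light. It sets out from 8: silver benzoate and Et3N in aqueous dioxane should give the homologous acid 2-[5-methoxy-6-(4-methoxyphenyl)-4-oxo-4H-pyran-2-yl]acetic acid F1 (Arndt–Eistert). Oxalyl chloride converts it into 2-[5-methoxy-6-(4-methoxyphenyl)-4-oxo-4H-pyran-2-yl]acetyl chloride F2. Slow addition of Et3N to F2 and 12 in ClCH2CH2Cl at rt removes HCl from the acidic methylene and re-enters the route at ketene 13, which is carried on to 17 by heating to 80 °C.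

2. Step 9. Bromine may be lost reductively, or methoxide may open the pyranone at C2 and the ring may reclose on the other phenoxide oxygen, which would exchange the C6 and C8 substituents. The fallback avoids halide and hot methoxide and follows the classical persulfate route. It sets out from 17: TBAF in THF should give 5,7-dihydroxy-3-methoxy-2-(4-methoxyphenyl)-6-methyl-4H-chromen-4-one F3. BnBr and K2CO3 in acetone alkylate only the non-chelated 7-OH to give 7-(benzyloxy)-5-hydroxy-3-methoxy-2-(4-methoxyphenyl)-6-methyl-4H-chromen-4-one F4. Elbs oxidation (K2S2O8, aqueous KOH/pyridine) attacks para to the 5-oxide and gives potassium 7-(benzyloxy)-5-hydroxy-3-methoxy-2-(4-methoxyphenyl)-6-methyl-4-oxo-4H-chromen-8-yl sulfate F5, which warm aqueous HCl hydrolyses to 7-(benzyloxy)-5,8-dihydroxy-3-methoxy-2-(4-methoxyphenyl)-6-methyl-4H-chromen-4-one F6. One equivalent of Me2SO4 with K2CO3 in acetone methylates the free 8-OH and leaves the chelated 5-OH, giving 7-(benzyloxy)-5-hydroxy-3,8-dimethoxy-2-(4-methoxyphenyl)-6-methyl-4H-chromen-4-one F7. Hydrogenolysis (H2, Pd/C, EtOAc) comes back to the route at 20.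

3. Step 3. Hydroxide or carbonate may add to C6 of the vinylogous acyl iodide and displace iodide, or protodeiodination may outrun transmetalation. The fallback changes the order of events so that the halide is coupled as its enolate, which is no longer an acceptor. It sets out from 2: Suzuki–Miyaura coupling with 4 (Pd(OAc)2/SPhos, K2CO3 3 equiv, dioxane/H2O, 80 °C) should give 5-hydroxy-2-(hydroxymethyl)-6-(4-methoxyphenyl)-4H-pyran-4-one F8. O-methylation of F8 with MeI and K2CO3 in DMF comes back to the route at 5.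

**Further compounds**

F1 | step 7 | 2-[5-methoxy-6-(4-methoxyphenyl)-4-oxo-4H-pyran-2-yl]acetic acid | COc1ccc(-c2oc(CC(=O)O)cc(=O)c2OC)cc1
F2 | step 7 | 2-[5-methoxy-6-(4-methoxyphenyl)-4-oxo-4H-pyran-2-yl]acetyl chloride | COc1ccc(-c2oc(CC(=O)Cl)cc(=O)c2OC)cc1
F3 | step 9 | 5,7-dihydroxy-3-methoxy-2-(4-methoxyphenyl)-6-methyl-4H-chromen-4-one | COc1ccc(-c2oc3cc(O)c(C)c(O)c3c(=O)c2OC)cc1
F4 | step 9 | 7-(benzyloxy)-5-hydroxy-3-methoxy-2-(4-methoxyphenyl)-6-methyl-4H-chromen-4-one | COc1ccc(-c2oc3cc(OCc4ccccc4)c(C)c(O)c3c(=O)c2OC)cc1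
F5 | step 9 | potassium 7-(benzyloxy)-5-hydroxy-3-methoxy-2-(4-methoxyphenyl)-6-methyl-4-oxo-4H-chromen-8-yl sulfate | [K+].COc1ccc(-c2oc3c(OS(=O)(=O)[O-])c(OCc4ccccc4)c(C)c(O)c3c(=O)c2OC)cc1
F6 | step 9 | 7-(benzyloxy)-5,8-dihydroxy-3-methoxy-2-(4-methoxyphenyl)-6-methyl-4H-chromen-4-one | COc1ccc(-c2oc3c(O)c(OCc4ccccc4)c(C)c(O)c3c(=O)c2OC)cc1
F7 | step 9 | 7-(benzyloxy)-5-hydroxy-3,8-dimethoxy-2-(4-methoxyphenyl)-6-methyl-4H-chromen-4-one | COc1ccc(-c2oc3c(OC)c(OCc4ccccc4)c(C)c(O)c3c(=O)c2OC)cc1
F8 | step 3 | 5-hydroxy-2-(hydroxymethyl)-6-(4-methoxyphenyl)-4H-pyran-4-one | COc1ccc(-c2oc(CO)cc(=O)c2O)cc1
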